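## Structural features

The target 17 is an achiral bibenzyl: ring A and ring B are joined by a two-carbon bridge Cα–Cβ, and three 4-hydroxybenzyl groups hang on the two rings as diarylmethanes. Ring A is pentasubstituted, with methoxyl at a1, hydrogen at a2, hydroxyl at a3, 4-hydroxybenzyl groups at a4 and a6, and the bridge at a5, so a5 sits in a pocket between two benzylic methylenes. Ring B is a 1,3,5-trisubstituted benzene with the bridge at b1, a hydroxyl at b3 and a 4-hydroxybenzyl group at b5. There is no stereocentre, so no two stand next to each other; the route passes through only one, at Cα, and removes it again. The fragile features are the five free phenols (electron-rich, oxidisable, incompatible with organometallics), the three doubly benzylic CH2 groups (acidic towards strong base), and the single methyl ether, which must survive while five other oxygens are unmasked. The real difficulties are the crowding at a5 and the fact that a1 and a3 differ only as O-methyl versus O–H on an otherwise symmetrical ring. The key step exploits the fact that Cα–Cβ is an unfunctionalised ethylene between two aryl carbons, a5 and b1. A vinylboron unit can take ring A on Cα by migration from boron and ring B on Cβ from palladium, so the hindered a5 carbon enters as an aryllithium and never passes through palladium.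

## Logic of the disconnections

17 to 16. The five phenolic O–H bonds are traced back to five O–benzyl bonds. Free phenols cannot be carried through organolithium and palladium steps, and hydrogenolysis is the one unmasking that leaves the a1 methyl ether and the diarylmethane CH2 groups alone. The gain is that every earlier compound is a neutral polyether. The demand is one exhaustive hydrogenolysis on material free of catalyst poisons.

16 to 15. The Cα–H bond is replaced by Cα–B. This puts a boron handle where a conjunctive coupling leaves it and turns the inert CH2–CH2 bridge into a retron for a three-component reaction. The demand is a protodeboronation of a crowded secondary benzylic boronate that spares five benzyl ethers.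

15 to 6, 12 and 11. The bonds a5–Cα and Cβ–b1 are cut, leaving the bridge as the two carbons of 12. Cutting here divides the molecule into two arenes of similar size and one commercial C2 unit, and lets the crowded ring A act as a nucleophile through 13 and 14. The forward step needs clean bromine–lithium exchange in 6 without deprotonation of its CH2 groups, and a metallate shift that outruns direct boron-to-palladium transfer. Lithium bromide from the exchange is a known brake on this catalysis, so an alkali triflate is added to scavenge it.

6 to 3 and 5. The bonds a4–CH2 and a6–CH2 are cut. Both benzyl groups are identical, so one reagent, 5, serves twice, and the iodine atoms of 3 mark in advance where the carbon groups go while bromine is kept for step 9. This replaces a twofold Friedel–Crafts benzylation, which would expose three benzyl ethers to acid and leave the product open to further alkylation. The demand is coupling at two crowded C–I bonds without touching C–Br.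

3 to 2 to 1. Two C–I bonds and one O–benzyl bond are cut. The methoxyl/hydroxyl distinction of ring A is therefore bought with the first compound and never has to be created later. The demand is that iodination enters the two carbons flanking bromine and not the carbon between the two oxygens.

11 to 10 to 9. The O–S bond of the triflate and then the b1–O bond (from b1–Cl) are cut. A chloride is carried as a latent phenol because it survives the benzylation of ring B. The demand is a hydroxylation of an aryl chloride that leaves benzyl ethers intact.

9 to 8 and 5, 8 to 7, 5 to 4. The b5–CH2 bond is cut to the same zinc reagent 5 used for ring A. Ring B is taken from a bromo-chloro phenol and not from a dibromide, so the single benzylation is chemoselective and not statistical. The demand is coupling at C–Br only.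

## Other disconnections considered

Alternative 1: The cut goes through ring A itself (a4–a5 and a1–a2), which would be rebuilt from the ketone A1 and the α-benzylated enoate A2 that already carries ring B.
- Forward step: the more substituted enolate of A1 would add to A2 in a Michael reaction, and the methyl terminus would then close on the ester by Claisen condensation to give the dione A3. Iodine in methanol would aromatise A3 to the mono-methyl ether A4, and hydrogenolysis would give 17.
- In favour: the substitution pattern of ring A follows from connectivity, so no aromatic substitution has to be steered. On this point it is better than the chosen plan, whose step 2 relies on directing effects. The methyl ether appears during aromatisation, and because a4 and a6 carry the same group it does not matter which carbonyl is etherified. No cryogenic organolithium is needed, which is also better. The stereocentres of A3 are erased, so neither plan needs stereocontrol (equal).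
- Against: A2 is a trisubstituted enoate with a β-alkyl and an α-benzyl group, a poor acceptor that is prone to γ-deprotonation. A1 can enolise on either side, and only Michael addition from the methylene side followed by Claisen closure from the methyl side gives A3. The oxidant must act on a dione crowded at three adjacent carbons beside four electron-rich benzyloxyarenes that iodine can attack.
- Comparison: structurally more secure; mechanistically a chain of reversible steps against one irreversible organometallic sequence; no shorter, because A2 needs ring B built first and then homologated.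

Alternative 2: The cut removes the two hydroxyphenyl rings from the benzylic carbons on a4 and a6 (the two CH2–aryl bonds).
- Forward step: excess Grignard reagent A6 would deprotonate the hydroxymethyl groups of the bis-carbonate A5. Each alkoxide would take over the neighbouring Boc group, and the freed phenoxide would eliminate to an o-quinone methide stage that A6 captures at the exocyclic carbon. Two such cycles would give A7.
- In favour: both benzyl groups come from a cheap reagent without palladium or halogen selectivity, which is better than the chosen step 4 in reagent economy. The bridge would be installed before ring A is filled, so a5 is never the site of a late, crowded bond formation; this is also better. The final hydrogenolysis is the same (equal).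
- Against: A5 needs hydroxymethyl groups at a4 and a6 and the bridge at a5, which poses the same positional problem one stage earlier, and needs carbonate formation on phenols beside primary alcohols. The second elimination must start from a ring that is already a magnesium phenoxide. A7 has two equivalent free phenols, so the methyl ether can only come from a statistical mono-methylation to A4.
- Comparison: the chosen plan carries the methoxyl from compound 1 and never has to tell the ring A oxygens apart. Both key steps are demanding. The count is likely longer once A5 is included.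

Alternative 3: The cut again goes through ring A (a5–a6 and a4–a5), with the bridge appearing as a stilbene.
- Forward step: the dianion of the symmetrical diketone A8 would be acylated at one terminal methylene by the cinnamate A9. The other terminal methylene would then add to the new ketone and lose water to give the stilbene resorcinol A10. One phenol would be methylated and the whole hydrogenated to reach 17.
- In favour: this is the most convergent of the four plans and probably the shortest, which is better on step economy. Ring A and its link to the bridge form in one flask without a transition metal, which is better on reagent simplicity. The closing hydrogenation would saturate the stilbene and remove the benzyl groups together (equal endgame).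
- Against: the dianion must react at a secondary terminal carbon that bears a benzyl group. A9 invites conjugate addition. The acylated intermediate is more acidic than its precursor and quenches the dianion. Ring closure needs a further deprotonation at the far terminal methylene while O-cyclisation competes. A10 has two equivalent phenols, so the mono-methylation is statistical, as in alternative 2.
- Comparison: shorter and more biomimetic, but weaker in mechanistic security at the key step and in the methoxyl/hydroxyl differentiation, both of which the chosen plan settles by construction.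

Key step: step 9

Remark on the chemistry: 17 is achiral; 15 is racemic and its single stereocentre is removed in step 10. In the twofold substitutions (steps 2 and 4, and fallbacks that act twice on one ring) the two sites may react in either order, and the half-substituted species converge on one product and are not counted as separate intermediates.

Remark on the structures: the three coupling partners of step 9 and its product were checked atom by atom against 17 (five benzyl ethers, one methyl ether, boron on Cα) and are consistent, so no structure is altered. The changes concern how 6 and 11 are made and the halide scavenger in step 9.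

## Route

Step 1
Reactants: 1 3-bromo-5-methoxyphenol
Product: 2 1-(benzyloxy)-3-bromo-5-methoxybenzene
Conditions: BnBr (1.1 equiv.), K2CO3 (2 equiv.), DMF, 25 to 50 °C
Reagents that add atoms: benzyl bromide, BrCc1ccccc1
Why: Williamson ether synthesis; the phenoxide displaces bromide from the benzylic carbon, and the aryl bromide and methyl ether are inert to carbonate.

Step 2
Reactants: 2 1-(benzyloxy)-3-bromo-5-methoxybenzene
Product: 3 1-(benzyloxy)-3-bromo-2,4-diiodo-5-methoxybenzene
Conditions: N-iodosuccinimide (2.3 equiv.), CF3CO2H (0.3 equiv.), MeCN, 0 to 40 °C, dark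
Reagents that add atoms: N-iodosuccinimide, O=C1CCC(=O)N1I
Why: Electrophilic aromatic iodination; each carbon next to bromine is para to one alkoxy group and ortho to the other, whereas the third free carbon lies between both alkoxy groups and is the position resorcinol diethers substitute last; the unactivated phenyl ring of the benzyl ether should not react.

Step 3
Reactants: 4 4-(benzyloxy)benzyl chloride
Product: 5 4-(benzyloxy)benzylzinc chloride (LiCl-solvated THF solution, titrated and used in steps 4 and 6)
Conditions: Zn dust (1.5 equiv., activated with BrCH2CH2Br and Me3SiCl), LiCl (1.5 equiv.), THF, 25 °C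
Reagents that add atoms: zinc, [Zn]
Why: Direct oxidative insertion of zinc into the benzylic C–Cl bond, made fast at room temperature by LiCl, which clears the organozinc from the metal surface; the aryl benzyl ether is inert and slow addition of 4 limits Wurtz-type homocoupling.

Step 4
Reactants: 3 1-(benzyloxy)-3-bromo-2,4-diiodo-5-methoxybenzene, 5 4-(benzyloxy)benzylzinc chloride (2.5 equiv.)
Product: 6 1-(benzyloxy)-2,4-bis[4-(benzyloxy)benzyl]-3-bromo-5-methoxybenzene
Conditions: Pd2(dba)3 (2.5 mol%), P(2-furyl)3 (10 mol%), THF, 25 to 50 °C
Reagents that add atoms: none
Why: Twofold Negishi coupling; zerovalent palladium inserts into C–I far faster than into the doubly flanked C–Br, the benzylzinc reagent has no β-hydrogen, and the small, weakly donating furylphosphine keeps transmetalation fast at the crowded centres without activating the bromide.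

Step 5
Reactants: 7 3-bromo-5-chlorophenol
Product: 8 1-(benzyloxy)-3-bromo-5-chlorobenzene
Conditions: BnBr (1.1 equiv.), K2CO3 (2 equiv.), DMF, 25 to 50 °C
Reagents that add atoms: benzyl bromide, BrCc1ccccc1
Why: Williamson ether synthesis, as in step 1; both aryl halides are inert.

Step 6
Reactants: 8 1-(benzyloxy)-3-bromo-5-chlorobenzene, 5 4-(benzyloxy)benzylzinc chloride (1.2 equiv.)
Product: 9 1-(benzyloxy)-3-[4-(benzyloxy)benzyl]-5-chlorobenzene
Conditions: Pd(PPh3)4 (3 mol%), THF, 60 °C
Reagents that add atoms: none
Why: Negishi coupling; with a triarylphosphine catalyst oxidative addition occurs at C–Br and not at C–Cl, so the single benzylation is chemoselective and cannot run on to a bis-adduct.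

Step 7
Reactants: 9 1-(benzyloxy)-3-[4-(benzyloxy)benzyl]-5-chlorobenzene
Product: 10 3-(benzyloxy)-5-[4-(benzyloxy)benzyl]phenol
Conditions: Pd2(dba)3 (2 mol%), tBuXPhos (8 mol%), KOH (3 equiv.), 1,4-dioxane/H2O 1:1, 100 °C; then dilute HCl
Reagents that add atoms: potassium hydroxide, [K+].[OH-]
Why: Palladium-catalysed hydroxylation of an aryl chloride; the bulky di-tert-butylbiarylphosphine promotes C–O reductive elimination from the arylpalladium hydroxide, and benzyl ethers and the diarylmethane are stable to aqueous hydroxide.

Step 8
Reactants: 10 3-(benzyloxy)-5-[4-(benzyloxy)benzyl]phenol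
Product: 11 3-(benzyloxy)-5-[4-(benzyloxy)benzyl]phenyl trifluoromethanesulfonate
Conditions: (CF3SO2)2O (1.2 equiv.), pyridine (2 equiv.), CH2Cl2, 0 °C
Reagents that add atoms: trifluoromethanesulfonic anhydride, O=S(=O)(OS(=O)(=O)C(F)(F)F)C(F)(F)F
Why: O-sulfonylation of the only free hydroxyl; it gives the electrophile whose counter-ion does not bind palladium.

Step 9
Reactants: 6 1-(benzyloxy)-2,4-bis[4-(benzyloxy)benzyl]-3-bromo-5-methoxybenzene, 12 vinylboronic acid pinacol ester, 11 3-(benzyloxy)-5-[4-(benzyloxy)benzyl]phenyl trifluoromethanesulfonate
Product: 15 racemic penta-O-benzyl bibenzyl Cα-pinacol boronate, via ring A aryllithium 13 (not isolated), via lithium vinylborate complex 14 (not isolated)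
Conditions: LiC(CH3)3 (2.0 equiv.), Et2O, −78 °C; 12 (1.0 equiv.), −78 °C to rt; solvent exchange to THF; NaOSO2CF3 (2 equiv.), Pd(OAc)2 (3 mol%), 1,1'-bis(dicyclohexylphosphino)ferrocene Fe(C5H4PCy2)2 (3.6 mol%), 11 (1.1 equiv.), 60 °C
Reagents that add atoms: none
Why: Bromine–lithium exchange with two equivalents of LiC(CH3)3 at −78 °C is far faster than deprotonation of the diarylmethane or benzyl ether CH2 groups and gives 13, which is trapped at once at the empty boron orbital of 12 to give the four-coordinate vinylborate 14. Oxidative addition of 11 to zerovalent palladium gives, because triflate does not bind, a cationic aryl complex of divalent palladium that coordinates the vinyl group of 14. This activation triggers a 1,2-metallate shift in which ring A moves from boron to Cα (bond a5–Cα) anti to palladium while Cβ becomes bonded to palladium, and reductive elimination then forms Cβ–b1 and returns zerovalent palladium. The closest known reaction type is the palladium-catalysed three-component conjunctive cross-coupling of vinylboron ate complexes with aryl triflates, applied here with a doubly ortho-substituted migrating aryl group. No ring is closed. The one new stereocentre, Cα, forms racemic under the achiral bisphosphine and needs no control, because step 10 replaces boron by hydrogen. The selectivity needed is metallate shift over direct boron-to-palladium transfer of the aryl or vinyl group: the two ortho benzyl groups make direct transfer of ring A very slow, the cationic palladium favours alkene binding, the wide bite angle speeds reductive elimination over β-hydride elimination, and the sodium triflate keeps bromide from the exchange off palladium.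

Step 10
Reactants: 15 racemic penta-O-benzyl bibenzyl Cα-pinacol boronate
Product: 16 1-(benzyloxy)-2,4-bis[4-(benzyloxy)benzyl]-3-{2-[3-(benzyloxy)-5-(4-(benzyloxy)benzyl)phenyl]ethyl}-5-methoxybenzene
Conditions: CsF (2 equiv.), H2O (2 equiv.), 1,4-dioxane, 60 °C
Reagents that add atoms: none
Why: Fluoride-promoted protodeboronation of a benzylic boronic ester; fluoride adds to boron and the benzylic C–B bond is cleaved with protonation by water, and the stereocentre at Cα disappears as it becomes CH2.

Step 11
Reactants: 16 1-(benzyloxy)-2,4-bis[4-(benzyloxy)benzyl]-3-{2-[3-(benzyloxy)-5-(4-(benzyloxy)benzyl)phenyl]ethyl}-5-methoxybenzene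
Product: 17 2,4-bis(4-hydroxybenzyl)-3-{2-[3-hydroxy-5-(4-hydroxybenzyl)phenyl]ethyl}-5-methoxyphenol (CNP0204120.0)
Conditions: H2 (1 atm), 10% Pd/C, THF/MeOH 1:1, rt
Reagents that add atoms: none
Why: Catalytic hydrogenolysis of five aryl benzyl ethers at their benzylic C–O bonds; the aryl methyl ether, the diarylmethane C–C bonds and the bibenzyl bridge are not cleaved under these neutral conditions.

## Compound list

1 | 3-bromo-5-methoxyphenol | COc1cc(O)cc(Br)c1 | starting material
2 | 1-(benzyloxy)-3-bromo-5-methoxybenzene | COc1cc(Br)cc(OCc2ccccc2)c1 | intermediate
3 | 1-(benzyloxy)-3-bromo-2,4-diiodo-5-methoxybenzene | COc1cc(OCc2ccccc2)c(I)c(Br)c1I | intermediate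
4 | 4-(benzyloxy)benzyl chloride | ClCc1ccc(OCc2ccccc2)cc1 | starting material
5 | 4-(benzyloxy)benzylzinc chloride (LiCl-solvated, THF solution) | Cl[Zn]Cc1ccc(OCc2ccccc2)cc1 | intermediate
6 | 1-(benzyloxy)-2,4-bis[4-(benzyloxy)benzyl]-3-bromo-5-methoxybenzene (ring A bromide) | COc1cc(OCc2ccccc2)c(Cc2ccc(OCc3ccccc3)cc2)c(Br)c1Cc1ccc(OCc2ccccc2)cc1 | intermediate
7 | 3-bromo-5-chlorophenol | Oc1cc(Cl)cc(Br)c1 | starting material
8 | 1-(benzyloxy)-3-bromo-5-chlorobenzene | Clc1cc(Br)cc(OCc2ccccc2)c1 | intermediate
9 | 1-(benzyloxy)-3-[4-(benzyloxy)benzyl]-5-chlorobenzene | Clc1cc(OCc2ccccc2)cc(Cc2ccc(OCc3ccccc3)cc2)c1 | intermediate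
10 | 3-(benzyloxy)-5-[4-(benzyloxy)benzyl]phenol | Oc1cc(OCc2ccccc2)cc(Cc2ccc(OCc3ccccc3)cc2)c1 | intermediate
11 | 3-(benzyloxy)-5-[4-(benzyloxy)benzyl]phenyl trifluoromethanesulfonate (ring B triflate) | O=S(=O)(Oc1cc(OCc2ccccc2)cc(Cc2ccc(OCc3ccccc3)cc2)c1)C(F)(F)F | intermediate
12 | vinylboronic acid pinacol ester (4,4,5,5-tetramethyl-2-vinyl-1,3,2-dioxaborolane) | C=CB1OC(C)(C)C(C)(C)O1 | starting material
13 | {3-(benzyloxy)-2,6-bis[4-(benzyloxy)benzyl]-5-methoxyphenyl}lithium (not isolated) | COc1cc(OCc2ccccc2)c(Cc2ccc(OCc3ccccc3)cc2)c([Li])c1Cc1ccc(OCc2ccccc2)cc1 | intermediate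
14 | lithium {3-(benzyloxy)-2,6-bis[4-(benzyloxy)benzyl]-5-methoxyphenyl}(vinyl)(pinacolato)borate (not isolated) | [Li+].COc1cc(OCc2ccccc2)c(Cc2ccc(OCc3ccccc3)cc2)c([B-]2(C=C)OC(C)(C)C(C)(C)O2)c1Cc1ccc(OCc2ccccc2)cc1 | intermediate
15 | racemic 2-{1-[3-(benzyloxy)-2,6-bis(4-(benzyloxy)benzyl)-5-methoxyphenyl]-2-[3-(benzyloxy)-5-(4-(benzyloxy)benzyl)phenyl]ethyl}-4,4,5,5-tetramethyl-1,3,2-dioxaborolane | COc1cc(OCc2ccccc2)c(Cc2ccc(OCc3ccccc3)cc2)c(C(Cc2cc(OCc3ccccc3)cc(Cc3ccc(OCc4ccccc4)cc3)c2)B2OC(C)(C)C(C)(C)O2)c1Cc1ccc(OCc2ccccc2)cc1 | intermediate
16 | 1-(benzyloxy)-2,4-bis[4-(benzyloxy)benzyl]-3-{2-[3-(benzyloxy)-5-(4-(benzyloxy)benzyl)phenyl]ethyl}-5-methoxybenzene | COc1cc(OCc2ccccc2)c(Cc2ccc(OCc3ccccc3)cc2)c(CCc2cc(OCc3ccccc3)cc(Cc3ccc(OCc4ccccc4)cc3)c2)c1Cc1ccc(OCc2ccccc2)cc1 | intermediate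
17 | 2,4-bis(4-hydroxybenzyl)-3-{2-[3-hydroxy-5-(4-hydroxybenzyl)phenyl]ethyl}-5-methoxyphenol | COc1cc(O)c(Cc2ccc(O)cc2)c(CCc2cc(O)cc(Cc3ccc(O)cc3)c2)c1Cc1ccc(O)cc1 | target

## Step count and least certain steps

Total step count: 11. Longest linear sequence: 7 steps (steps 5, 6, 7, 8, 9, 10, 11). The ring A branch (steps 1, 2, 4) and the zinc reagent (step 3) converge on it.

Step 9 (key step). What may go wrong:
- proton transfer to the crowded aryllithium before it reaches boron, which would return debrominated ring A;
- in the palladium stage, transfer of the vinyl group from boron to palladium ahead of the metallate shift, because the migrating aryl group is shielded by two benzyl groups;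
- slowing of the cationic pathway by residual bromide.

Fallback: it sets out from 11 and 6 and comes back at 16, bypassing 15 and step 10. A Suzuki–Miyaura vinylation of 11 with 12 (PdCl2(dppf), K2CO3, 1,4-dioxane/H2O, 80 °C) should give the styrene 1-(benzyloxy)-3-[4-(benzyloxy)benzyl]-5-vinylbenzene F1. Anti-Markovnikov hydroboration with 9-borabicyclo[3.3.1]nonane in THF should give the alkylborane 9-{2-[3-(benzyloxy)-5-(4-(benzyloxy)benzyl)phenyl]ethyl}-9-borabicyclo[3.3.1]nonane F2, used in solution. A B-alkyl Suzuki–Miyaura coupling of F2 with 6 (Pd(OAc)2, SPhos, K3PO4, THF/H2O, 65 °C) should then form a5–Cα and give 16. The approach changes from a three-component coupling to a two-component sp3–sp2 coupling in which the bridge is first built on ring B. The price is that 6 must undergo oxidative addition, which dialkylbiarylphosphine ligands are known to allow for doubly ortho-substituted aryl bromides.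

Step 4. What may go wrong: erosion of the iodide-over-bromide selectivity once the catalyst is pushed to complete the second coupling, or stalling after the first coupling because the remaining iodide is crowded, leaving mixtures that are hard to separate.

Fallback: it sets out from 3 and comes back at 6, with no palladium.
- Iodine–magnesium exchange with iPrMgCl·LiCl (THF, −40 °C) is much faster than bromine–magnesium exchange.
- The arylmagnesium is added to 4-(benzyloxy)benzaldehyde, and the exchange–addition cycle is repeated in the same flask on the second iodide.
- This should give the bis-carbinol {4-(benzyloxy)-2-bromo-6-methoxy-1,3-phenylene}bis{[4-(benzyloxy)phenyl]methanol} F3 as a mixture of diastereomers of no consequence.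
- Ionic hydrogenation of both doubly benzylic alcohols (Et3SiH, CF3CO2H, CH2Cl2, 0 °C) should give 6.

The low temperature guards against loss of magnesium bromide from the ortho-bromo arylmagnesium.

Step 2. What may go wrong: stalling of the second iodination, which must enter a position between bromine and an ether oxygen on a ring already deactivated by the first iodine; forcing it may divert iodine to the carbon between the two oxygens.

Fallback: it sets out from 2 and comes back at 6, replacing steps 2 and 4 and making no compound outside the list (entry F0). It is a twofold Friedel–Crafts benzylation of 2 with 4 (2.2 equiv.) in (CF3)2CHOH at 0 to 25 °C, a medium that ionises p-alkoxybenzyl chlorides without a Lewis acid. The first benzyl group activates the ring for the second substitution, the reverse of the deactivation by the first iodine. Its own hazards are further alkylation and attack between the oxygens, which is why it is the reserve and not the main route.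

Step 10. What may go wrong: slow cleavage of the C–B bond, because the boronate sits beside a doubly ortho-substituted ring that hinders both fluoride coordination and flattening of the benzylic carbon; prolonged heating then risks adventitious oxidation.

Fallback: it sets out from 15 and comes back at 17.
- Oxidation (NaBO3·4H2O, THF/H2O, rt) should give the racemic alcohol 1-{3-(benzyloxy)-2,6-bis[4-(benzyloxy)benzyl]-5-methoxyphenyl}-2-{3-(benzyloxy)-5-[4-(benzyloxy)benzyl]phenyl}ethan-1-ol F4.
- Dehydration with the Burgess reagent (toluene, 80 °C) should give the stilbene 1-(benzyloxy)-2,4-bis[4-(benzyloxy)benzyl]-3-[(E)-2-{3-(benzyloxy)-5-[4-(benzyloxy)benzyl]phenyl}ethenyl]-5-methoxybenzene F5.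
- Hydrogenation under the conditions of step 11 should saturate the alkene and remove the five benzyl groups in one operation.

Further compounds

F1 | step 9 | 1-(benzyloxy)-3-[4-(benzyloxy)benzyl]-5-vinylbenzene | C=Cc1cc(OCc2ccccc2)cc(Cc2ccc(OCc3ccccc3)cc2)c1
F2 | step 9 | 9-{2-[3-(benzyloxy)-5-(4-(benzyloxy)benzyl)phenyl]ethyl}-9-borabicyclo[3.3.1]nonane | C(Cc1cc(OCc2ccccc2)cc(Cc2ccc(OCc3ccccc3)cc2)c1)B1C2CCCC1CCC2
F3 | step 4 | {4-(benzyloxy)-2-bromo-6-methoxy-1,3-phenylene}bis{[4-(benzyloxy)phenyl]methanol} (mixture of diastereomers) | COc1cc(OCc2ccccc2)c(C(O)c2ccc(OCc3ccccc3)cc2)c(Br)c1C(O)c1ccc(OCc2ccccc2)cc1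
F0 | step 2 | none | none
F4 | step 10 | racemic 1-{3-(benzyloxy)-2,6-bis[4-(benzyloxy)benzyl]-5-methoxyphenyl}-2-{3-(benzyloxy)-5-[4-(benzyloxy)benzyl]phenyl}ethan-1-ol | COc1cc(OCc2ccccc2)c(Cc2ccc(OCc3ccccc3)cc2)c(C(O)Cc2cc(OCc3ccccc3)cc(Cc3ccc(OCc4ccccc4)cc3)c2)c1Cc1ccc(OCc2ccccc2)cc1
F5 | step 10 | 1-(benzyloxy)-2,4-bis[4-(benzyloxy)benzyl]-3-[(E)-2-{3-(benzyloxy)-5-[4-(benzyloxy)benzyl]phenyl}ethenyl]-5-methoxybenzene | COc1cc(OCc2ccccc2)c(Cc2ccc(OCc3ccccc3)cc2)c(/C=C/c2cc(OCc3ccccc3)cc(Cc3ccc(OCc4ccccc4)cc3)c2)c1Cc1ccc(OCc2ccccc2)cc1
A1 | alternative 1 | 4-[4-(benzyloxy)phenyl]butan-2-one | CC(=O)CCc1ccc(OCc2ccccc2)cc1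
A2 | alternative 1 | methyl (E)-2-[4-(benzyloxy)benzyl]-5-{3-(benzyloxy)-5-[4-(benzyloxy)benzyl]phenyl}pent-2-enoate | COC(=O)/C(Cc1ccc(OCc2ccccc2)cc1)=C/CCc1cc(OCc2ccccc2)cc(Cc2ccc(OCc3ccccc3)cc2)c1
A3 | alternative 1 | all-trans (meso) 4,6-bis[4-(benzyloxy)benzyl]-5-{2-[3-(benzyloxy)-5-(4-(benzyloxy)benzyl)phenyl]ethyl}cyclohexane-1,3-dione | O=C1CC(=O)[C@H](Cc2ccc(OCc3ccccc3)cc2)[C@@H](CCc2cc(OCc3ccccc3)cc(Cc3ccc(OCc4ccccc4)cc3)c2)[C@@H]1Cc1ccc(OCc2ccccc2)cc1
A4 | alternative 1 | 2,4-bis[4-(benzyloxy)benzyl]-3-{2-[3-(benzyloxy)-5-(4-(benzyloxy)benzyl)phenyl]ethyl}-5-methoxyphenol | COc1cc(O)c(Cc2ccc(OCc3ccccc3)cc2)c(CCc2cc(OCc3ccccc3)cc(Cc3ccc(OCc4ccccc4)cc3)c2)c1Cc1ccc(OCc2ccccc2)cc1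
A5 | alternative 2 | di-tert-butyl {5-[2-(3-(benzyloxy)-5-(4-(benzyloxy)benzyl)phenyl)ethyl]-4,6-bis(hydroxymethyl)-1,3-phenylene} dicarbonate | CC(C)(C)OC(=O)Oc1cc(OC(=O)OC(C)(C)C)c(CO)c(CCc2cc(OCc3ccccc3)cc(Cc3ccc(OCc4ccccc4)cc3)c2)c1CO
A6 | alternative 2 | 4-(benzyloxy)phenylmagnesium bromide | Br[Mg]c1ccc(OCc2ccccc2)cc1
A7 | alternative 2 | 4,6-bis[4-(benzyloxy)benzyl]-5-{2-[3-(benzyloxy)-5-(4-(benzyloxy)benzyl)phenyl]ethyl}benzene-1,3-diol | Oc1cc(O)c(Cc2ccc(OCc3ccccc3)cc2)c(CCc2cc(OCc3ccccc3)cc(Cc3ccc(OCc4ccccc4)cc3)c2)c1Cc1ccc(OCc2ccccc2)cc1
A8 | alternative 3 | 1,7-bis[4-(benzyloxy)phenyl]heptane-3,5-dione | O=C(CCc1ccc(OCc2ccccc2)cc1)CC(=O)CCc1ccc(OCc2ccccc2)cc1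
A9 | alternative 3 | methyl (E)-3-{3-(benzyloxy)-5-[4-(benzyloxy)benzyl]phenyl}prop-2-enoate | COC(=O)/C=C/c1cc(OCc2ccccc2)cc(Cc2ccc(OCc3ccccc3)cc2)c1
A10 | alternative 3 | 4,6-bis[4-(benzyloxy)benzyl]-5-[(E)-2-{3-(benzyloxy)-5-[4-(benzyloxy)benzyl]phenyl}ethenyl]benzene-1,3-diol | Oc1cc(O)c(Cc2ccc(OCc3ccccc3)cc2)c(/C=C/c2cc(OCc3ccccc3)cc(Cc3ccc(OCc4ccccc4)cc3)c2)c1Cc1ccc(OCc2ccccc2)cc1
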